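**Retrosynthetic overview**

1. Locants are germacrane-type: ten-membered carbocycle C1–C10, oxirane on C1/C10 (C14 methyl on C10), C4=C15H2, C5–OH, C6–O (lactone), C7, C8–O (angelate), C9, lactone C11(=C13H2)–C12. The target is traced back, by Shi epoxidation of a (Z)-C1=C10 olefin and Corey–Bakshi–Shibata reduction of a C5 ketone, to a ten-membered 4(15)-en-5-one.
2. That enone comes in one operation from a cyclohexanone (ring B: C5–C6–C7–C8–C9–C10) that carries on C10 the chain C1(OMs)–C2–C3–C4(Br)=C15. Ni/Cr alkenylation of the C5 ketone forms the C4–C5 bond and closes six-membered ring A (C1–C2–C3–C4–C5–C10); the alkoxide then cuts C5–C10 by Grob fragmentation, a four-carbon ring expansion from six to ten.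
3. Enabling feature: in the target the oxygen-bearing C5 lies across the ring from the oxirane carbon C10, and its neighbour C4 carries the methylidene. An imagined C5–C10 bond folds the carbocycle into a cis-decalin (rings A and B) in which O–C5–C10–C1–X is a Grob array, C4 is an alkenyl donor for a C5 carbonyl, and C1=C10 (the later oxirane) is the olefin the fragmentation makes.
4. The cyclohexanone is assembled by angelate ester formation at C8, cis-lactone closure by carboxylate SN2 at a C6 bromo ketone, acrolein-acetal cuprate addition at C7 anti to C8–OSi, and methylation plus aldol with 4-bromopent-4-enal at C10, all on (S)-4-silyloxycyclohex-2-enone made by Noyori reduction of a commercial enone ketal.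
5. Ring order: ring B (purchased six-membered ring) → γ-lactone → transient ring A → ten-membered ring (by fragmentation) → oxirane.

Key step: step 14

Remark: in the target the two ring carbons on the oxirane (C2, C9) are cis, H6 and H7 are cis (cis-fused lactone), and C8–O is trans to the C7–C11 bond. The route therefore aims at a (Z)-C1=C10 olefin, a cis-lactone and a 7,8-trans arrangement.

**Route**

Step 1
Reactants: 1 ethyl acetate; 2 2,3-dibromoprop-1-ene
Product: 4 ethyl 4-bromopent-4-enoate, via lithium enolate of ethyl acetate 3 (not isolated)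
Conditions: LiN(i-Pr)2, THF, −78 °C; then 2, DMPU, −78 → −20 °C
Reagents that add atoms: none
Why: Alkylation of the ester lithium enolate at the allylic C–Br bond of 2 (SN2, the vinylic bromide being inert) gives the 2-bromoallyl homologue of the acetate, and no stereocentre is formed.

Step 2
Reactants: 4 ethyl 4-bromopent-4-enoate
Product: 5 4-bromopent-4-enal
Conditions: i-Bu2AlH (1.05 equiv), CH2Cl2, −78 °C; MeOH, then aq potassium sodium tartrate
Reagents that add atoms: none
Why: Partial ester reduction with i-Bu2AlH at low temperature stops at the aluminium hemiacetal, which collapses to the aldehyde on work-up, and no stereocentre is formed.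

Step 3
Reactants: 6 1,4-dioxaspiro[4.5]dec-6-en-8-one
Product: 7 (8S)-1,4-dioxaspiro[4.5]dec-6-en-8-ol
Conditions: RuCl(p-cymene)[(S,S)-TsDPEN] (1 mol %), HCO2Na, Bu4NCl, CH2Cl2/H2O, 25 °C
Reagents that add atoms: none
Why: Noyori asymmetric transfer hydrogenation reduces the enone carbonyl in the 1,2 sense, and with the alkenyl group taking the place of the aryl group of aryl ketones the (S,S) catalyst should set the S carbinol that becomes C8.

Step 4
Reactants: 7 (8S)-1,4-dioxaspiro[4.5]dec-6-en-8-ol
Product: 8 (8S)-8-(tert-butyldimethylsilyloxy)-1,4-dioxaspiro[4.5]dec-6-ene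
Conditions: TBSCl, imidazole, DMF, 25 °C
Reagents that add atoms: tert-butyldimethylsilyl chloride, CC(C)(C)[Si](C)(C)Cl
Why: Standard silylation of a secondary allylic alcohol, which leaves the stereocentre untouched.

Step 5
Reactants: 8 (8S)-8-(tert-butyldimethylsilyloxy)-1,4-dioxaspiro[4.5]dec-6-ene
Product: 9 (4S)-4-(tert-butyldimethylsilyloxy)cyclohex-2-en-1-one
Conditions: PPTS (0.1 equiv), THF/H2O (4:1), 50 °C
Reagents that add atoms: water, O
Why: Mild acid hydrolysis of the allylic ketal releases the carbonyl in conjugation with the olefin (net 1,3-transposition of the enone) while the silyl ether and its stereocentre survive.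

Step 6
Reactants: 9 (4S)-4-(tert-butyldimethylsilyloxy)cyclohex-2-en-1-one
Product: 11 (4S,6RS)-4-(tert-butyldimethylsilyloxy)-6-methylcyclohex-2-en-1-one, via lithium dienolate of the silyloxy enone 10 (not isolated)
Conditions: LiN(i-Pr)2, THF, −78 °C; MeI, DMPU, −78 → −40 °C
Reagents that add atoms: iodomethane, CI
Why: Kinetic deprotonation of the enone at the alpha-prime carbon (the later C10) and SN2 methylation of the cross-conjugated dienolate install C14, and the epimer mixture at this carbon is of no consequence because it is enolized again in step 7.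

Step 7
Reactants: 11 (4S,6RS)-4-(tert-butyldimethylsilyloxy)-6-methylcyclohex-2-en-1-one; 5 4-bromopent-4-enal
Product: 13 (4S,6R)-6-[(1R)-4-bromo-1-hydroxypent-4-en-1-yl]-4-(tert-butyldimethylsilyloxy)-6-methylcyclohex-2-en-1-one, via lithium dienolate of the methyl enone 12 (not isolated)
Conditions: LiN(i-Pr)2, THF, −78 °C; 5, −78 °C, 15 min; AcOH/THF quench at −78 °C
Reagents that add atoms: none
Why: Aldol addition of the only possible, ring-locked E enolate through a closed chair transition state should place ring carbon C9 anti to the new C1 hydroxyl (1R with 10R), the relationship that later dictates the Z olefin, while attack anti to the C8 silyloxy group should set 10R, and addition on the other face with the same C1/C10 relationship would converge at step 14.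

Step 8
Reactants: 13 (4S,6R)-6-[(1R)-4-bromo-1-hydroxypent-4-en-1-yl]-4-(tert-butyldimethylsilyloxy)-6-methylcyclohex-2-en-1-one
Product: 14 (1R)-4-bromo-1-[(1R,5S)-5-(tert-butyldimethylsilyloxy)-1-methyl-2-oxocyclohex-3-en-1-yl]pent-4-en-1-yl methanesulfonate
Conditions: MsCl, Et3N, CH2Cl2, −10 °C
Reagents that add atoms: methanesulfonyl chloride, CS(=O)(=O)Cl
Why: Sulfonylation through sulfene converts the hindered C1 hydroxyl with retention into the nucleofuge for step 14, and the quaternary C10 next to it blocks both elimination towards the ketone and SN2 displacement in the steps that follow.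

Step 9
Reactants: 14 (1R)-4-bromo-1-[(1R,5S)-5-(tert-butyldimethylsilyloxy)-1-methyl-2-oxocyclohex-3-en-1-yl]pent-4-en-1-yl methanesulfonate; 15 2-bromo-3,3-diethoxyprop-1-ene
Product: 18 (1R)-4-bromo-1-[(1R,4R,5S)-5-(tert-butyldimethylsilyloxy)-4-(3,3-diethoxyprop-1-en-2-yl)-1-methyl-2-(trimethylsilyloxy)cyclohex-2-en-1-yl]pent-4-en-1-yl methanesulfonate, via 2-lithioacrolein diethyl acetal 16 (not isolated), via lithium dialkenylcuprate 17 (not isolated)
Conditions: 15, t-BuLi, Et2O, −78 °C; CuBr·SMe2, −78 → −45 °C; TMSCl then 14, THF, −78 °C; Et3N/aq NaHCO3 work-up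
Reagents that add atoms: chlorotrimethylsilane, C[Si](C)(C)Cl
Why: Conjugate addition of the lithium dialkenylcuprate of 2-lithioacrolein diethyl acetal (an acrylate alpha-anion equivalent) to the gamma-silyloxy enone anti to the C8–O bond sets C7 with C11 trans to O8, and TMSCl traps the enolate regiospecifically as the C5=C6 silyl enol ether.

Step 10
Reactants: 18 (1R)-4-bromo-1-[(1R,4R,5S)-5-(tert-butyldimethylsilyloxy)-4-(3,3-diethoxyprop-1-en-2-yl)-1-methyl-2-(trimethylsilyloxy)cyclohex-2-en-1-yl]pent-4-en-1-yl methanesulfonate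
Product: 19 (1R)-4-bromo-1-[(1R,3S,4R,5S)-3-bromo-5-(tert-butyldimethylsilyloxy)-4-(3,3-diethoxyprop-1-en-2-yl)-1-methyl-2-oxocyclohexyl]pent-4-en-1-yl methanesulfonate
Conditions: NBS, NaHCO3, THF, −78 → 0 °C
Reagents that add atoms: N-bromosuccinimide, O=C1CCC(=O)N1Br
Why: Electrophilic bromination of the silyl enol ether occurs at C6 on the face anti to the new C7 substituent, which places the bromide trans to the side arm as the SN2 lactonization of step 12 requires.

Step 11
Reactants: 19 (1R)-4-bromo-1-[(1R,3S,4R,5S)-3-bromo-5-(tert-butyldimethylsilyloxy)-4-(3,3-diethoxyprop-1-en-2-yl)-1-methyl-2-oxocyclohexyl]pent-4-en-1-yl methanesulfonate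
Product: 20 (1R)-4-bromo-1-[(1R,3S,4R,5S)-3-bromo-5-hydroxy-1-methyl-2-oxo-4-(3-oxoprop-1-en-2-yl)cyclohexyl]pent-4-en-1-yl methanesulfonate
Conditions: aq HF (48 %), MeCN, 0 → 25 °C
Reagents that add atoms: water, O
Why: Aqueous HF hydrolyses the diethyl acetal to the 2-substituted acrolein and cleaves the secondary silyl ether in one operation, the bromo ketone, mesylate and vinyl bromide being acid-stable and no stereocentre being touched.

Step 12
Reactants: 20 (1R)-4-bromo-1-[(1R,3S,4R,5S)-3-bromo-5-hydroxy-1-methyl-2-oxo-4-(3-oxoprop-1-en-2-yl)cyclohexyl]pent-4-en-1-yl methanesulfonate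
Product: 22 (1R)-4-bromo-1-[(3aR,4S,6R,7aR)-4-hydroxy-6-methyl-3-methylidene-2,7-dioxooctahydro-1-benzofuran-6-yl]pent-4-en-1-yl methanesulfonate, via acrylic acid intermediate 21 (not isolated)
Conditions: NaClO2, NaH2PO4, 2-methylbut-2-ene, t-BuOH/H2O, 0 °C; then NaHCO3 (to pH 8), DMF, 25 °C
Reagents that add atoms: sodium chlorite, [Na+].[O-]Cl=O
Why: Pinnick oxidation turns the enal into the acrylic acid, whose carboxylate displaces the activated alpha-keto bromide by intramolecular SN2 (5-exo-tet) with inversion, so the lactone oxygen at C6 ends cis to the C7–C11 bond (cis-fused methylene lactone), and an epimeric bromide would equilibrate through the enol and funnel to the same lactone.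

Step 13
Reactants: 22 (1R)-4-bromo-1-[(3aR,4S,6R,7aR)-4-hydroxy-6-methyl-3-methylidene-2,7-dioxooctahydro-1-benzofuran-6-yl]pent-4-en-1-yl methanesulfonate; 23 angelic acid
Product: 25 (3aR,4S,6R,7aR)-6-[(1R)-4-bromo-1-(methanesulfonyloxy)pent-4-en-1-yl]-6-methyl-3-methylidene-2,7-dioxooctahydro-1-benzofuran-4-yl (2Z)-2-methylbut-2-enoate, via angelic trichlorobenzoic mixed anhydride 24 (not isolated)
Conditions: 23, 2,4,6-trichlorobenzoyl chloride, Et3N, toluene, 25 °C; then 22, 60 °C
Reagents that add atoms: none
Why: Yamaguchi esterification without a nucleophilic catalyst acylates the C8 hydroxyl at the less hindered angeloyl carbonyl of the mixed anhydride with retention at C8, a protocol chosen because it is known to preserve the Z geometry of the angelate.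

Step 14
Reactants: 25 (3aR,4S,6R,7aR)-6-[(1R)-4-bromo-1-(methanesulfonyloxy)pent-4-en-1-yl]-6-methyl-3-methylidene-2,7-dioxooctahydro-1-benzofuran-4-yl (2Z)-2-methylbut-2-enoate
Product: 28 (1(10)Z,6R,7R,8S)-8-angeloyloxy-5-oxogermacra-1(10),4(15),11(13)-trien-12,6-olide, via alkenylchromium dichloride 26 (not isolated), via tricyclic chromium alkoxide 27 (not isolated)
Conditions: CrCl2 (6 equiv), NiCl2 (2 mol %), degassed DMSO (0.01 M), 25 °C, then 50 °C
Reagents that add atoms: none
Why: Proposed new method: zerovalent nickel inserts into the C4–Br bond and hands the alkenyl group to chromium, the alkenyl–CrCl2 species 26 adds to the C5 ketone (forming the C4–C5 bond and the cis-fused ring A of alkoxide 27), and the trivalent chromium alkoxide, with its C5–C10 bond antiperiplanar to the equatorial C1–OMs bond, then undergoes Grob fragmentation in which the oxygen lone pair re-forms the C5 carbonyl, the ring-fusion bond C5–C10 breaks, C1=C10 forms and mesylate leaves, so the bicyclo[4.4.0] core opens to the ten-membered ring with the C4(=CH2)–C5(=O) enone in place. The closest known reaction types are the Nozaki–Hiyama–Kishi alkenylation of ketones and the SmI2 Barbier cyclization/Grob fragmentation cascade of iodoalkyl keto sulfonates, and what is new is an alkenylchromium donor combined with a chromium alkoxide as the fragmenting species in one flask. The only ring closed directly is the transient six-membered ring A, by 6-exo-trig attack on the carbonyl, whereas the ten-membered ring is released, not closed, when the shared C5–C10 bond is cut. No new stereocentre survives because C5 returns to sp2, and the olefin geometry is fixed by the 1R,10R relationship from step 7, since with the mesylate antiperiplanar to C5–C10 the ring carbons C2 and C9 are gauche and end cis (Z) whichever ring fusion forms. The step needs addition to the ketone rather than to the lactone, the angelate or the conjugated alkenes, which the carbonyl selectivity of alkenylchromium reagents and the six-membered transition state should secure, and it needs fragmentation rather than survival of 27, which the aligned secondary mesylate, the strain of the all-cis tricycle, the gain of enone conjugation and warming in DMSO are expected to secure.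

Step 15
Reactants: 28 (1(10)Z,6R,7R,8S)-8-angeloyloxy-5-oxogermacra-1(10),4(15),11(13)-trien-12,6-olide
Product: 29 (1(10)Z,5S,6R,7R,8S)-8-angeloyloxy-5-hydroxygermacra-1(10),4(15),11(13)-trien-12,6-olide
Conditions: (S)-2-methyl-CBS-oxazaborolidine (1 equiv), catecholborane, toluene/CH2Cl2, −78 °C; MeOH quench
Reagents that add atoms: none
Why: Corey–Bakshi–Shibata reduction reduces only the enone carbonyl in the 1,2 sense, and with the 1,1-disubstituted alkenyl arm (C4) acting as the large group the S catalyst should deliver hydride to the face that gives 5S, reagent control being relied on to override the bias of the medium ring.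

Step 16
Reactants: 29 (1(10)Z,5S,6R,7R,8S)-8-angeloyloxy-5-hydroxygermacra-1(10),4(15),11(13)-trien-12,6-olide
Product: 30 (1R,5S,6R,7R,8S,10S)-8-angeloyloxy-1,10-epoxy-5-hydroxygermacra-4(15),11(13)-dien-12,6-olide (CNP0227074.3)
Conditions: D-fructose-derived ketone (1,2:4,5-di-O-isopropylidene-D-erythro-2,3-hexodiulo-2,6-pyranose, 0.3 equiv), Oxone (2KHSO5·KHSO4·K2SO4), K2CO3, Bu4NHSO4, MeCN/CH2(OMe)2/aq Na2B4O7 buffer, 0 °C
Reagents that add atoms: potassium peroxymonosulfate, [K+].[O-]S(=O)(=O)OO
Why: In this Shi epoxidation the chiral dioxirane should attack only the electron-rich trisubstituted Z C1=C10 bond (the allylic-alcohol methylidene and the two conjugated alkenes being less nucleophilic), stereospecifically giving the cis-oxirane, and by the spiro transition-state model for trisubstituted ring olefins (as for 1-arylcyclohexenes) on the face that yields 1R,10S.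

**Compound list**

1 | ethyl acetate | CCOC(C)=O | starting material
2 | 2,3-dibromoprop-1-ene | C=C(Br)CBr | starting material
3 | lithium enolate of ethyl acetate | C=C([O-])OCC.[Li+] | intermediate (not isolated)
4 | ethyl 4-bromopent-4-enoate | CCOC(=O)CCC(Br)=C | intermediate
5 | 4-bromopent-4-enal | O=CCCC(Br)=C | intermediate
6 | 1,4-dioxaspiro[4.5]dec-6-en-8-one | O=C1C=CC2(CC1)OCCO2 | starting material
7 | (8S)-1,4-dioxaspiro[4.5]dec-6-en-8-ol | C12(OCCO1)C=C[C@@H](O)CC2 | intermediate
8 | (8S)-8-(tert-butyldimethylsilyloxy)-1,4-dioxaspiro[4.5]dec-6-ene | C12(OCCO1)C=C[C@@H](O[Si](C)(C)C(C)(C)C)CC2 | intermediate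
9 | (4S)-4-(tert-butyldimethylsilyloxy)cyclohex-2-en-1-one | O=C1C=C[C@@H](O[Si](C)(C)C(C)(C)C)CC1 | intermediate
10 | lithium (4S)-4-(tert-butyldimethylsilyloxy)cyclohexa-1,5-dien-1-olate | [Li+].[O-]C1=CC[C@H](O[Si](C)(C)C(C)(C)C)C=C1 | intermediate (not isolated)
11 | (4S,6RS)-4-(tert-butyldimethylsilyloxy)-6-methylcyclohex-2-en-1-one (epimer mixture at the methyl-bearing carbon) | O=C1C=C[C@@H](O[Si](C)(C)C(C)(C)C)CC1C | intermediate
12 | lithium (4S)-4-(tert-butyldimethylsilyloxy)-2-methylcyclohexa-1,5-dien-1-olate | [Li+].[O-]C1=C(C)C[C@H](O[Si](C)(C)C(C)(C)C)C=C1 | intermediate (not isolated)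
13 | (4S,6R)-6-[(1R)-4-bromo-1-hydroxypent-4-en-1-yl]-4-(tert-butyldimethylsilyloxy)-6-methylcyclohex-2-en-1-one | O=C1C=C[C@@H](O[Si](C)(C)C(C)(C)C)C[C@]1(C)[C@H](O)CCC(Br)=C | intermediate
14 | (1R)-4-bromo-1-[(1R,5S)-5-(tert-butyldimethylsilyloxy)-1-methyl-2-oxocyclohex-3-en-1-yl]pent-4-en-1-yl methanesulfonate | O=C1C=C[C@@H](O[Si](C)(C)C(C)(C)C)C[C@]1(C)[C@H](OS(C)(=O)=O)CCC(Br)=C | intermediate
15 | 2-bromo-3,3-diethoxyprop-1-ene | C=C(Br)C(OCC)OCC | starting material
16 | (3,3-diethoxyprop-1-en-2-yl)lithium | [Li]C(=C)C(OCC)OCC | intermediate (not isolated)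
17 | lithium bis(3,3-diethoxyprop-1-en-2-yl)cuprate | [Li+].C=C([Cu-]C(=C)C(OCC)OCC)C(OCC)OCC | intermediate (not isolated)
18 | (1R)-4-bromo-1-[(1R,4R,5S)-5-(tert-butyldimethylsilyloxy)-4-(3,3-diethoxyprop-1-en-2-yl)-1-methyl-2-(trimethylsilyloxy)cyclohex-2-en-1-yl]pent-4-en-1-yl methanesulfonate | C[Si](C)(C)OC1=C[C@H](C(=C)C(OCC)OCC)[C@@H](O[Si](C)(C)C(C)(C)C)C[C@]1(C)[C@H](OS(C)(=O)=O)CCC(Br)=C | intermediate
19 | (1R)-4-bromo-1-[(1R,3S,4R,5S)-3-bromo-5-(tert-butyldimethylsilyloxy)-4-(3,3-diethoxyprop-1-en-2-yl)-1-methyl-2-oxocyclohexyl]pent-4-en-1-yl methanesulfonate | O=C1[C@@H](Br)[C@H](C(=C)C(OCC)OCC)[C@@H](O[Si](C)(C)C(C)(C)C)C[C@]1(C)[C@H](OS(C)(=O)=O)CCC(Br)=C | intermediate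
20 | (1R)-4-bromo-1-[(1R,3S,4R,5S)-3-bromo-5-hydroxy-1-methyl-2-oxo-4-(3-oxoprop-1-en-2-yl)cyclohexyl]pent-4-en-1-yl methanesulfonate | O=C1[C@@H](Br)[C@H](C(=C)C=O)[C@@H](O)C[C@]1(C)[C@H](OS(C)(=O)=O)CCC(Br)=C | intermediate
21 | 2-{(1R,2S,4R,6S)-2-bromo-4-[(1R)-4-bromo-1-(methanesulfonyloxy)pent-4-en-1-yl]-6-hydroxy-4-methyl-3-oxocyclohexyl}prop-2-enoic acid | O=C1[C@@H](Br)[C@H](C(=C)C(=O)O)[C@@H](O)C[C@]1(C)[C@H](OS(C)(=O)=O)CCC(Br)=C | intermediate (not isolated)
22 | (1R)-4-bromo-1-[(3aR,4S,6R,7aR)-4-hydroxy-6-methyl-3-methylidene-2,7-dioxooctahydro-1-benzofuran-6-yl]pent-4-en-1-yl methanesulfonate | C=C1C(=O)O[C@@H]2[C@H]1[C@@H](O)C[C@](C)([C@H](OS(C)(=O)=O)CCC(Br)=C)C2=O | intermediate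
23 | angelic acid, (2Z)-2-methylbut-2-enoic acid | C/C=C(/C)C(=O)O | starting material
24 | (2Z)-2-methylbut-2-enoic 2,4,6-trichlorobenzoic anhydride | C/C=C(/C)C(=O)OC(=O)c1c(Cl)cc(Cl)cc1Cl | intermediate (not isolated)
25 | (3aR,4S,6R,7aR)-6-[(1R)-4-bromo-1-(methanesulfonyloxy)pent-4-en-1-yl]-6-methyl-3-methylidene-2,7-dioxooctahydro-1-benzofuran-4-yl (2Z)-2-methylbut-2-enoate | C=C1C(=O)O[C@@H]2[C@H]1[C@@H](OC(=O)/C(C)=C\C)C[C@](C)([C@H](OS(C)(=O)=O)CCC(Br)=C)C2=O | intermediate
26 | alkenylchromium dichloride of 25 (C4–CrCl2 in place of C4–Br) | C=C1C(=O)O[C@@H]2[C@H]1[C@@H](OC(=O)/C(C)=C\C)C[C@](C)([C@H](OS(C)(=O)=O)CCC(=C)[Cr](Cl)Cl)C2=O | intermediate (not isolated)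
27 | tricyclic chromium alkoxide: cis-fused ring A/ring B C5 alkoxide with the C4–C5 bond formed, C4 methylidene and C1 mesylate retained | C=C1C(=O)O[C@@H]2[C@H]1[C@@H](OC(=O)/C(C)=C\C)C[C@]3(C)[C@H](OS(C)(=O)=O)CCC(=C)[C@]23O[Cr](Cl)Cl | intermediate (not isolated)
28 | (1(10)Z,6R,7R,8S)-8-angeloyloxy-5-oxogermacra-1(10),4(15),11(13)-trien-12,6-olide | C=C1C(=O)O[C@@H]2[C@H]1[C@@H](OC(=O)/C(C)=C\C)C/C(C)=C\CCC(=C)C2=O | intermediate
29 | (1(10)Z,5S,6R,7R,8S)-8-angeloyloxy-5-hydroxygermacra-1(10),4(15),11(13)-trien-12,6-olide | C=C1C(=O)O[C@@H]2[C@H]1[C@@H](OC(=O)/C(C)=C\C)C/C(C)=C\CCC(=C)[C@@H]2O | intermediate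
30 | (1R,5S,6R,7R,8S,10S)-8-angeloyloxy-1,10-epoxy-5-hydroxygermacra-4(15),11(13)-dien-12,6-olide (CNP0227074.3) | C=C1C(=O)O[C@@H]2[C@H]1[C@@H](OC(=O)/C(C)=C\C)C[C@]1(C)O[C@@H]1CCC(=C)[C@@H]2O | target

**Step count and risks**

Total step count: 16. Longest linear sequence: 14 steps (steps 3–16, from 6 to 30).

Steps most likely to fail:

1. Step 14 (Proposed new method). The trivalent chromium alkoxide may be too weakly electron-releasing to fragment in the flask, so the sequence could stall after ring closure. Prolonged contact with excess CrCl2 could also reductively cleave the alpha-acyloxy ketone or enone before or after fragmentation. Fallback with known chemistry, setting out from 25: the two events are separated. The Nozaki–Hiyama–Kishi ring closure alone (CrCl2, catalytic NiCl2, DMSO, 25 °C, aqueous work-up) is used to isolate the tricyclic tertiary alcohol F1. This 1,3-diol monomesylate is then submitted to a classical Wharton-type Grob fragmentation with KN(SiMe3)2 in THF at −78 → 0 °C, where the potassium alkoxide fragments reliably, and the route is rejoined at 28.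

2. Step 15. Facial selectivity may be poor if the catalyst preference and the conformational bias of the ten-membered ring oppose each other, and conjugate reduction of the exocyclic enone by the borane may compete. Fallback, setting out from 28: substrate-controlled Luche reduction (NaBH4, CeCl3·7H2O, MeOH, −78 °C) is used instead. Should it deliver the C5 epimer, the (5R)-alcohol F2, this is inverted by Mitsunobu reaction with chloroacetic acid (PPh3, DIAD, THF, 0 °C) to the (5S)-chloroacetate F3. The chloroacetyl group is then removed with thiourea/NaHCO3 in EtOH, which spares the angelate and the lactone, and the route is rejoined at 29.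

3. Step 16. The dioxirane may attack the wrong face of the flexible ring if catalyst and substrate are mismatched, and the basic buffer may open the lactone or add to the methylene lactone. Fallback, setting out from 28: the order of the last two events is reversed and the oxidation is run without base. Peracid epoxidation (m-CPBA, NaHCO3, CH2Cl2, 0 °C) is carried out on the enone, where C1=C10 is the only nucleophilic olefin and the rigid enone conformer presents its outer face, to give the epoxy ketone F4. Corey–Bakshi–Shibata reduction of F4 under the conditions of step 15 then rejoins the route at 30.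

**Further compounds**

F1 | step 14 | tricyclic tertiary alcohol (protonated form of 27: cis-fused ring A/ring B C5 carbinol, C1 mesylate retained) | C=C1C(=O)O[C@@H]2[C@H]1[C@@H](OC(=O)/C(C)=C\C)C[C@]3(C)[C@H](OS(C)(=O)=O)CCC(=C)[C@]23O
F2 | step 15 | (1(10)Z,5R,6R,7R,8S)-8-angeloyloxy-5-hydroxygermacra-1(10),4(15),11(13)-trien-12,6-olide | C=C1C(=O)O[C@@H]2[C@H]1[C@@H](OC(=O)/C(C)=C\C)C/C(C)=C\CCC(=C)[C@H]2O
F3 | step 15 | (1(10)Z,5S,6R,7R,8S)-8-angeloyloxy-5-(chloroacetoxy)germacra-1(10),4(15),11(13)-trien-12,6-olide | C=C1C(=O)O[C@@H]2[C@H]1[C@@H](OC(=O)/C(C)=C\C)C/C(C)=C\CCC(=C)[C@@H]2OC(=O)CCl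
F4 | step 16 | (1R,6R,7R,8S,10S)-8-angeloyloxy-1,10-epoxy-5-oxogermacra-4(15),11(13)-dien-12,6-olide | C=C1C(=O)O[C@@H]2[C@H]1[C@@H](OC(=O)/C(C)=C\C)C[C@]1(C)O[C@@H]1CCC(=C)C2=O
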